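**Plan**
1. Retrosynthesis cuts the C14–C15 sp2–sp2 bond last (alkenyl–alkenyl Stille coupling of a C19 iodide and a C21 stannane), then C14'–C15' (stannylvinylation), C11=C12 and C11'=C12' (Horner–Wadsworth–Emmons with one C4 iodophosphonate), C6–C7 and C6'–C7' (acetylide addition to one ring ketone) and the O–C3 bond of the oxygen bridge.
2. Enabling feature: C14 is the unsubstituted CH terminus of the C13=C14 alkene and C15 the CH terminus of the C15=C15' alkene, so the bond between them is a single bond of the nonaene that a stereoretentive coupling can make between the finished 7-oxabicyclo[2.2.1]heptane end ring and the finished cyclohexanetriol end ring, both unprotected.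
3. Forward: ketoisophorone gives a (4S)-hydroxy enone and then one enynediol (cyclohexene ring plus C7–C11) common to both halves; left half: oxirane, oxygen bridge (bicycle), then C12–C14; right half: oxirane, triol, C12'–C14', then C15'/C15; the two chains are joined last.
4. Stereochemistry: one catalytic transfer hydrogenation sets C3; C6 follows from axial acetylide addition cis to O3; C5 comes from hydroxyl-directed epoxidation (C6–OH directs in the left half, C3–OH in the right half, giving the two C5 epimers) and hydride opening; C3 is inverted in both halves (ring closure on the left, Mitsunobu on the right); all alkenes are E through trans-reduction, HWE and stereoretentive couplings.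

Key step: step 22

Remark: ring and chain atoms are referred to by carotenoid numbering (C1 gem-dimethyl carbon, C3 oxygenated CH, C5 methyl-bearing carbon, C6 chain-bearing carbon, chain C7 to C15, primes for the right half); the target is taken as drawn, left end (3R,5R,6S) with the C5 hydroxyl on the face of the oxygen bridge, right end (3'R,5'S,6'S).
Assumption: the (S,S)-configured ruthenium catalyst is taken to deliver the (4S)-alcohol 2 (CH/π model for alkenyl ketones); the mirror-image catalyst would be used if the sense were opposite.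

**Step 1**
Reactants: 1 2,6,6-trimethylcyclohex-2-ene-1,4-dione (ketoisophorone)
Product: 2 (4S)-4-hydroxy-2,6,6-trimethylcyclohex-2-en-1-one
Conditions: RuCl[(S,S)-TsDPEN](p-cymene) (cat.), HCO2H, Et3N, CH2Cl2, rt
Reagents that add atoms: none
Why: Noyori-type asymmetric transfer hydrogenation should reduce only the unhindered C4 carbonyl (the other carbonyl is flanked by a quaternary carbon and a methyl-bearing alkene carbon), and the chiral ruthenium hydride differentiates the two faces of that ketone through its CH/π contact with the enone, which sets the carbinol centre (carotenoid C3) as S.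

**Step 2**
Reactants: 3 (2E)-3-methylpent-2-en-4-yn-1-ol
Product: 4 tert-butyl(dimethyl){[(2E)-3-methylpent-2-en-4-yn-1-yl]oxy}silane
Conditions: TBSCl, imidazole, DMF, 0 °C to rt
Reagents that add atoms: tert-butyl(chloro)dimethylsilane, CC(C)(C)[Si](C)(C)Cl
Why: Imidazole-promoted silyl ether formation masks the primary hydroxyl so that only the alkyne C–H is acidic in step 3 and the C9=C10 alkene carries no directing hydroxyl in the later epoxidations.

**Step 3**
Reactants: 2 (4S)-4-hydroxy-2,6,6-trimethylcyclohex-2-en-1-one; 4 tert-butyl(dimethyl){[(2E)-3-methylpent-2-en-4-yn-1-yl]oxy}silane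
Product: 6 (1S,4S)-1-[(3E)-5-{[tert-butyl(dimethyl)silyl]oxy}-3-methylpent-3-en-1-yn-1-yl]-2,6,6-trimethylcyclohex-2-ene-1,4-diol, via lithium acetylide 5 (not isolated)
Conditions: 4 (2.3 equiv), n-BuLi, THF, −78 °C; then 2, −78 to 0 °C
Reagents that add atoms: none
Why: Lithium acetylide 1,2-addition to the hindered enone carbonyl (the first equivalent only deprotonates the hydroxyl of 2) should occur by axial attack on the envelope conformer that keeps the C3 oxygen pseudoequatorial, on the face away from the pseudoaxial C1 methyl, which places the alkynyl group cis to the C3 oxygen and sets C6 as S.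

**Step 4**
Reactants: 6 (1S,4S)-1-[(3E)-5-{[tert-butyl(dimethyl)silyl]oxy}-3-methylpent-3-en-1-yn-1-yl]-2,6,6-trimethylcyclohex-2-ene-1,4-diol
Product: 7 (1S,4S)-4-[(3E)-5-{[tert-butyl(dimethyl)silyl]oxy}-3-methylpent-3-en-1-yn-1-yl]-4-hydroxy-3,5,5-trimethylcyclohex-2-en-1-yl acetate
Conditions: Ac2O, pyridine, DMAP (cat.), CH2Cl2, 0 °C
Reagents that add atoms: acetic anhydride, CC(=O)OC(C)=O
Why: Nucleophile-catalysed acylation is selective for the secondary allylic hydroxyl over the tertiary propargylic hydroxyl buried between two fully substituted carbons, and it removes the C3 hydroxyl as a directing group for step 5.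

**Step 5**
Reactants: 7 (1S,4S)-4-[(3E)-5-{[tert-butyl(dimethyl)silyl]oxy}-3-methylpent-3-en-1-yn-1-yl]-4-hydroxy-3,5,5-trimethylcyclohex-2-en-1-yl acetate
Product: 8 (1R,2S,5R,6R)-5-[(3E)-5-{[tert-butyl(dimethyl)silyl]oxy}-3-methylpent-3-en-1-yn-1-yl]-5-hydroxy-4,4,6-trimethyl-7-oxabicyclo[4.1.0]heptan-2-yl acetate (oxirane cis to the tertiary hydroxyl)
Conditions: VO(acac)2 (cat.), t-BuOOH, CH2Cl2, 0 °C to rt
Reagents that add atoms: tert-butyl hydroperoxide, CC(C)(C)OO
Why: In this vanadium-catalysed hydroxyl-directed epoxidation only the free tertiary C6 hydroxyl can bind the metal peroxide, so oxygen should be delivered to the C4=C5 bond on the face of that hydroxyl (anti to the acetoxy group and to the side chain), which sets C4 and C5 with the C5–O bond on the face the left end needs, while the enyne alkene, which has no free allylic hydroxyl, is left alone.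

**Step 6**
Reactants: 8 (1R,2S,5R,6R)-5-[(3E)-5-{[tert-butyl(dimethyl)silyl]oxy}-3-methylpent-3-en-1-yn-1-yl]-5-hydroxy-4,4,6-trimethyl-7-oxabicyclo[4.1.0]heptan-2-yl acetate
Product: 9 (1R,2S,5R,6R)-5-[(3E)-5-{[tert-butyl(dimethyl)silyl]oxy}-3-methylpent-3-en-1-yn-1-yl]-4,4,6-trimethyl-7-oxabicyclo[4.1.0]heptane-2,5-diol
Conditions: K2CO3 (cat.), MeOH, 0 °C
Reagents that add atoms: none
Why: Base-catalysed transesterification frees the secondary C3 hydroxyl without touching the trisubstituted oxirane or the silyl ether.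

**Step 7**
Reactants: 9 (1R,2S,5R,6R)-5-[(3E)-5-{[tert-butyl(dimethyl)silyl]oxy}-3-methylpent-3-en-1-yn-1-yl]-4,4,6-trimethyl-7-oxabicyclo[4.1.0]heptane-2,5-diol
Product: 11 (1R,2R,4R,5R)-1-[(3E)-5-{[tert-butyl(dimethyl)silyl]oxy}-3-methylpent-3-en-1-yn-1-yl]-2,7,7-trimethyl-3,8-dioxatricyclo[3.2.1.0(2,4)]octane (exo-oxirane on the 7-oxabicyclo[2.2.1]heptane), via epoxy mesylate 10 (not isolated)
Conditions: MsCl, Et3N, CH2Cl2, 0 °C; then NaH, THF, 0 °C to rt
Reagents that add atoms: none
Why: Selective mesylation of the only secondary hydroxyl is followed by an intramolecular Williamson etherification in which the C6 alkoxide attacks C3 from the face opposite the leaving group through a boat-like transition state, closing the 7-oxabicyclo[2.2.1]heptane with inversion at C3 while the C5 oxygen is still locked in the oxirane so that no 1,3-fragmentation can compete.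

**Step 8**
Reactants: 11 (1R,2R,4R,5R)-1-[(3E)-5-{[tert-butyl(dimethyl)silyl]oxy}-3-methylpent-3-en-1-yn-1-yl]-2,7,7-trimethyl-3,8-dioxatricyclo[3.2.1.0(2,4)]octane
Product: 12 (1R,2R,4R)-1-[(3E)-5-{[tert-butyl(dimethyl)silyl]oxy}-3-methylpent-3-en-1-yn-1-yl]-2,6,6-trimethyl-7-oxabicyclo[2.2.1]heptan-2-ol
Conditions: LiEt3BH, THF, 0 °C to reflux
Reagents that add atoms: none
Why: Epoxide reduction by the strongly nucleophilic borohydride should take the SN2 course at the secondary oxirane carbon C4 from the endo face, which leaves the C5–O bond untouched and gives the tertiary C5 hydroxyl on the face of the oxygen bridge with the configuration fixed in step 5.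

**Step 9**
Reactants: 12 (1R,2R,4R)-1-[(3E)-5-{[tert-butyl(dimethyl)silyl]oxy}-3-methylpent-3-en-1-yn-1-yl]-2,6,6-trimethyl-7-oxabicyclo[2.2.1]heptan-2-ol
Product: 14 (1S,2R,4R)-1-[(1E,3E)-5-hydroxy-3-methylpenta-1,3-dien-1-yl]-2,6,6-trimethyl-7-oxabicyclo[2.2.1]heptan-2-ol, via vinylsilane 13 (not isolated)
Conditions: [Cp*Ru(MeCN)3]PF6 (cat.), (EtO)3SiH, CH2Cl2, 0 °C to rt; then TBAF, CuI (cat.), THF, rt
Reagents that add atoms: none
Why: Ruthenium-catalysed trans-hydrosilylation of the internal alkyne gives a (Z)-vinylsilane (either regioisomer leads to the same alkene) and fluoride-mediated protodesilylation replaces silicon by hydrogen with retention, so the alkyne becomes the (E)-C7=C8 alkene without needing a propargylic hydroxyl, and the same fluoride cleaves the primary silyl ether.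

**Step 10**
Reactants: 14 (1S,2R,4R)-1-[(1E,3E)-5-hydroxy-3-methylpenta-1,3-dien-1-yl]-2,6,6-trimethyl-7-oxabicyclo[2.2.1]heptan-2-ol
Product: 15 (2E,4E)-5-[(1S,2R,4R)-2-hydroxy-2,6,6-trimethyl-7-oxabicyclo[2.2.1]heptan-1-yl]-3-methylpenta-2,4-dienal
Conditions: MnO2, CH2Cl2, rt
Reagents that add atoms: none
Why: MnO2 oxidation is specific for the primary allylic alcohol, the tertiary hydroxyl and the bridged ether being inert, and gives the dienal without touching the alkene geometry.

**Step 11**
Reactants: 16 prop-2-yn-1-ol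
Product: 18 (2E)-3-iodo-2-methylprop-2-en-1-ol, via alkenylalane 17 (not isolated)
Conditions: AlMe3, Cp2ZrCl2 (cat.), CH2Cl2, 0 °C to rt; then I2, THF, −30 °C
Reagents that add atoms: trimethylaluminium, C[Al](C)C; iodine, II
Why: Zirconium-catalysed syn-carboalumination of the terminal alkyne (Negishi carboalumination) places methyl on the internal carbon and aluminium on the terminal carbon, and iodinolysis of the C–Al bond with retention gives the (E)-iodoalkene.

**Step 12**
Reactants: 18 (2E)-3-iodo-2-methylprop-2-en-1-ol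
Product: 19 (1E)-3-bromo-1-iodo-2-methylprop-1-ene
Conditions: CBr4, PPh3, CH2Cl2, 0 °C
Reagents that add atoms: carbon tetrabromide, BrC(Br)(Br)Br
Why: Appel bromination converts the primary allylic alcohol into the bromide under neutral conditions that leave the alkenyl iodide and its geometry untouched.

**Step 13**
Reactants: 19 (1E)-3-bromo-1-iodo-2-methylprop-1-ene
Product: 20 diethyl [(2E)-3-iodo-2-methylprop-2-en-1-yl]phosphonate
Conditions: P(OEt)3, neat, 100 °C
Reagents that add atoms: triethyl phosphite, CCOP(OCC)OCC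
Why: Michaelis–Arbuzov reaction of the allylic bromide gives the allylic phosphonate, the alkenyl iodide being inert to the phosphite.

**Step 14**
Reactants: 15 (2E,4E)-5-[(1S,2R,4R)-2-hydroxy-2,6,6-trimethyl-7-oxabicyclo[2.2.1]heptan-1-yl]-3-methylpenta-2,4-dienal; 20 diethyl [(2E)-3-iodo-2-methylprop-2-en-1-yl]phosphonate
Product: 22 (1S,2R,4R)-1-[(1E,3E,5E,7E)-8-iodo-3,7-dimethylocta-1,3,5,7-tetraen-1-yl]-2,6,6-trimethyl-7-oxabicyclo[2.2.1]heptan-2-ol, via lithiated phosphonate 21 (not isolated)
Conditions: 20 (2.2 equiv), LiHMDS, THF, −78 °C; then 15, −78 to 0 °C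
Reagents that add atoms: none
Why: Horner–Wadsworth–Emmons olefination of the dienal with the lithiated allylic phosphonate (one extra equivalent is consumed by the tertiary hydroxyl) should form the C11=C12 bond with E geometry through the favoured anti elimination pathway while the (E)-iodoalkene is carried through unchanged.

**Step 15**
Reactants: 6 (1S,4S)-1-[(3E)-5-{[tert-butyl(dimethyl)silyl]oxy}-3-methylpent-3-en-1-yn-1-yl]-2,6,6-trimethylcyclohex-2-ene-1,4-diol
Product: 23 (1S,2S,5R,6S)-5-[(3E)-5-{[tert-butyl(dimethyl)silyl]oxy}-3-methylpent-3-en-1-yn-1-yl]-4,4,6-trimethyl-7-oxabicyclo[4.1.0]heptane-2,5-diol (oxirane cis to the secondary hydroxyl and trans to the tertiary hydroxyl)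
Conditions: VO(acac)2 (cat.), t-BuOOH, CH2Cl2, 0 °C
Reagents that add atoms: tert-butyl hydroperoxide, CC(C)(C)OO
Why: In this vanadium-catalysed hydroxyl-directed epoxidation of the free diol the unhindered secondary allylic C3 hydroxyl should bind the metal far more readily than the tertiary C6 hydroxyl, so oxygen is delivered on the face of the C3 hydroxyl and C4 and C5 are set opposite to step 5, which gives the C5 configuration of the right end.

**Step 16**
Reactants: 23 (1S,2S,5R,6S)-5-[(3E)-5-{[tert-butyl(dimethyl)silyl]oxy}-3-methylpent-3-en-1-yn-1-yl]-4,4,6-trimethyl-7-oxabicyclo[4.1.0]heptane-2,5-diol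
Product: 24 (1S,2R,5R,6S)-5-[(3E)-5-{[tert-butyl(dimethyl)silyl]oxy}-3-methylpent-3-en-1-yn-1-yl]-5-hydroxy-4,4,6-trimethyl-7-oxabicyclo[4.1.0]heptan-2-yl benzoate
Conditions: PhCO2H, PPh3, DIAD, THF, 0 °C to rt
Reagents that add atoms: benzoic acid, OC(=O)c1ccccc1
Why: Mitsunobu esterification inverts the secondary C3 carbinol by SN2 attack of benzoate on the oxyphosphonium salt from the face opposite the oxirane, the tertiary hydroxyl being unreactive, which sets C3 as needed for the right end.

**Step 17**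
Reactants: 24 (1S,2R,5R,6S)-5-[(3E)-5-{[tert-butyl(dimethyl)silyl]oxy}-3-methylpent-3-en-1-yn-1-yl]-5-hydroxy-4,4,6-trimethyl-7-oxabicyclo[4.1.0]heptan-2-yl benzoate
Product: 25 (1S,2S,4R)-1-[(1E,3E)-5-{[tert-butyl(dimethyl)silyl]oxy}-3-methylpenta-1,3-dien-1-yl]-2,6,6-trimethylcyclohexane-1,2,4-triol
Conditions: LiAlH4, THF, 0 °C to reflux
Reagents that add atoms: none
Why: LiAlH4 does three known jobs in one operation, namely reductive cleavage of the benzoate, trans-diaxial hydride opening of the oxirane at the secondary carbon C4 (delivered from the adjacent C3 alkoxyaluminate on the face opposite the oxirane oxygen, leaving the tertiary C5 hydroxyl) and hydroxyl-directed trans-hydroalumination of the propargylic alkyne, which gives the (E)-C7=C8 alkene on hydrolysis.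

**Step 18**
Reactants: 25 (1S,2S,4R)-1-[(1E,3E)-5-{[tert-butyl(dimethyl)silyl]oxy}-3-methylpenta-1,3-dien-1-yl]-2,6,6-trimethylcyclohexane-1,2,4-triol
Product: 26 (1S,2S,4R)-1-[(1E,3E)-5-hydroxy-3-methylpenta-1,3-dien-1-yl]-2,6,6-trimethylcyclohexane-1,2,4-triol
Conditions: TBAF, THF, 0 °C to rt
Reagents that add atoms: none
Why: Fluoride-mediated desilylation frees the primary allylic alcohol under conditions that do not affect the tertiary allylic alcohol.

**Step 19**
Reactants: 26 (1S,2S,4R)-1-[(1E,3E)-5-hydroxy-3-methylpenta-1,3-dien-1-yl]-2,6,6-trimethylcyclohexane-1,2,4-triol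
Product: 27 (2E,4E)-3-methyl-5-[(1S,2S,4R)-1,2,4-trihydroxy-2,6,6-trimethylcyclohexyl]penta-2,4-dienal
Conditions: MnO2, CH2Cl2, rt
Reagents that add atoms: none
Why: MnO2 oxidises only the primary allylic alcohol, because the secondary hydroxyl is not allylic and the tertiary allylic hydroxyl cannot be oxidised.

**Step 20**
Reactants: 27 (2E,4E)-3-methyl-5-[(1S,2S,4R)-1,2,4-trihydroxy-2,6,6-trimethylcyclohexyl]penta-2,4-dienal; 20 diethyl [(2E)-3-iodo-2-methylprop-2-en-1-yl]phosphonate
Product: 29 (1S,2S,4R)-1-[(1E,3E,5E,7E)-8-iodo-3,7-dimethylocta-1,3,5,7-tetraen-1-yl]-2,6,6-trimethylcyclohexane-1,2,4-triol, via sodiated phosphonate 28 (not isolated)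
Conditions: 20 (4.5 equiv), NaHMDS, THF, −78 °C; then 27, −78 to 0 °C
Reagents that add atoms: none
Why: Horner–Wadsworth–Emmons olefination of the trihydroxy dienal with the sodium salt of the allylic phosphonate should form the E-configured C11'=C12' bond through the favoured anti elimination pathway, with three extra equivalents of the anion consumed by the free hydroxyls, which are spectators as their sodium alkoxides, and with the more dissociated sodium ion pair chosen to keep the olefination of this tri-alkoxide aldehyde fast at low temperature.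

**Step 21**
Reactants: 29 (1S,2S,4R)-1-[(1E,3E,5E,7E)-8-iodo-3,7-dimethylocta-1,3,5,7-tetraen-1-yl]-2,6,6-trimethylcyclohexane-1,2,4-triol; 30 (E)-1,2-bis(tributylstannyl)ethene
Product: 31 (1S,2S,4R)-1-[(1E,3E,5E,7E,9E)-3,7-dimethyl-10-(tributylstannyl)deca-1,3,5,7,9-pentaen-1-yl]-2,6,6-trimethylcyclohexane-1,2,4-triol
Conditions: PdCl2(MeCN)2 (cat.), 30 (4 equiv), DMF, rt, dark
Reagents that add atoms: none
Why: Stille coupling of the alkenyl iodide with an excess of the symmetrical distannane transfers one stannylvinyl unit (C15' and C15) with retention of both alkene geometries, the excess suppressing double coupling and the unpolar distannane being easily separated from the triol product.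

**Step 22**
Reactants: 22 (1S,2R,4R)-1-[(1E,3E,5E,7E)-8-iodo-3,7-dimethylocta-1,3,5,7-tetraen-1-yl]-2,6,6-trimethyl-7-oxabicyclo[2.2.1]heptan-2-ol; 31 (1S,2S,4R)-1-[(1E,3E,5E,7E,9E)-3,7-dimethyl-10-(tributylstannyl)deca-1,3,5,7,9-pentaen-1-yl]-2,6,6-trimethylcyclohexane-1,2,4-triol
Product: 32 (all-E)-(3R,5R,6S,3'R,5'S,6'S)-3,6-epoxy-5,6,5',6'-tetrahydro-β,β-carotene-5,3',5',6'-tetrol (target)
Conditions: Pd2(dba)3 (cat.), AsPh3, DMF, rt to 40 °C, degassed, dark
Reagents that add atoms: none
Why: Zerovalent palladium (from Pd2(dba)3, ligated by AsPh3) inserts into the C14–I bond of 22, the C15 alkenyl group is transferred from tin in the transmetalation that the weakly donating arsine accelerates, and reductive elimination forges the C14–C15 bond with retention of the C13=C14 and C15=C15' geometries. The closest known reaction type is the Stille alkenyl–alkenyl coupling of an (E)-2-methylalk-1-enyl iodide with an (E)-dienylstannane, as used for polyene assembly. No ring is closed and no stereocentre is created, so the six stereocentres and eight existing alkene geometries are carried in unchanged. The step needs chemoselectivity for the single C–I and single C–Sn terminus in the presence of four free hydroxyls, a tertiary allylic alcohol and a tertiary allylic bridged ether, which the neutral conditions free of base, acid and fluoride secure. It also needs preservation of E geometry along the new nonaene, which the stereospecific transmetalation and reductive elimination, the mild temperature and the exclusion of light and oxygen secure. Because the iodide sits on the unsubstituted terminus C14 and the stannane on the unhindered terminus C15, oxidative addition and transmetalation should both be fast and stannane homocoupling minor.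

**Compound list**
1 | 2,6,6-trimethylcyclohex-2-ene-1,4-dione (ketoisophorone) | CC1=CC(=O)CC(C)(C)C1=O | starting material
2 | (4S)-4-hydroxy-2,6,6-trimethylcyclohex-2-en-1-one | O=C1C(C)(C)C[C@H](O)C=C1C | intermediate
3 | (2E)-3-methylpent-2-en-4-yn-1-ol | C#C/C(C)=C/CO | starting material
4 | tert-butyl(dimethyl){[(2E)-3-methylpent-2-en-4-yn-1-yl]oxy}silane | C#C/C(C)=C/CO[Si](C)(C)C(C)(C)C | intermediate
5 | lithium (3E)-5-{[tert-butyl(dimethyl)silyl]oxy}-3-methylpent-3-en-1-yn-1-ide (lithium acetylide of 4) | [Li+].[C-]#C/C(C)=C/CO[Si](C)(C)C(C)(C)C | intermediate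
6 | (1S,4S)-1-[(3E)-5-{[tert-butyl(dimethyl)silyl]oxy}-3-methylpent-3-en-1-yn-1-yl]-2,6,6-trimethylcyclohex-2-ene-1,4-diol (common enynediol) | CC(C)(C)[Si](C)(C)OC/C=C(C)/C#C[C@]1(O)C(C)(C)C[C@H](O)C=C1C | intermediate
7 | (1S,4S)-4-[(3E)-5-{[tert-butyl(dimethyl)silyl]oxy}-3-methylpent-3-en-1-yn-1-yl]-4-hydroxy-3,5,5-trimethylcyclohex-2-en-1-yl acetate | CC(C)(C)[Si](C)(C)OC/C=C(C)/C#C[C@]1(O)C(C)(C)C[C@H](OC(C)=O)C=C1C | intermediate
8 | (1R,2S,5R,6R)-5-[(3E)-5-{[tert-butyl(dimethyl)silyl]oxy}-3-methylpent-3-en-1-yn-1-yl]-5-hydroxy-4,4,6-trimethyl-7-oxabicyclo[4.1.0]heptan-2-yl acetate | CC(C)(C)[Si](C)(C)OC/C=C(C)/C#C[C@]1(O)C(C)(C)C[C@H](OC(C)=O)[C@H]2O[C@@]12C | intermediate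
9 | (1R,2S,5R,6R)-5-[(3E)-5-{[tert-butyl(dimethyl)silyl]oxy}-3-methylpent-3-en-1-yn-1-yl]-4,4,6-trimethyl-7-oxabicyclo[4.1.0]heptane-2,5-diol | CC(C)(C)[Si](C)(C)OC/C=C(C)/C#C[C@]1(O)C(C)(C)C[C@H](O)[C@H]2O[C@@]12C | intermediate
10 | (1R,2S,5R,6R)-5-[(3E)-5-{[tert-butyl(dimethyl)silyl]oxy}-3-methylpent-3-en-1-yn-1-yl]-5-hydroxy-4,4,6-trimethyl-7-oxabicyclo[4.1.0]heptan-2-yl methanesulfonate | CC(C)(C)[Si](C)(C)OC/C=C(C)/C#C[C@]1(O)C(C)(C)C[C@H](OS(C)(=O)=O)[C@H]2O[C@@]12C | intermediate
11 | (1R,2R,4R,5R)-1-[(3E)-5-{[tert-butyl(dimethyl)silyl]oxy}-3-methylpent-3-en-1-yn-1-yl]-2,7,7-trimethyl-3,8-dioxatricyclo[3.2.1.0(2,4)]octane | CC(C)(C)[Si](C)(C)OC/C=C(C)/C#C[C@]12O[C@H](CC1(C)C)[C@H]1O[C@@]21C | intermediate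
12 | (1R,2R,4R)-1-[(3E)-5-{[tert-butyl(dimethyl)silyl]oxy}-3-methylpent-3-en-1-yn-1-yl]-2,6,6-trimethyl-7-oxabicyclo[2.2.1]heptan-2-ol | CC(C)(C)[Si](C)(C)OC/C=C(C)/C#C[C@]12O[C@H](CC1(C)C)C[C@@]2(C)O | intermediate
13 | (1S,2R,4R)-1-[(1Z,3E)-5-{[tert-butyl(dimethyl)silyl]oxy}-3-methyl-2-(triethoxysilyl)penta-1,3-dien-1-yl]-2,6,6-trimethyl-7-oxabicyclo[2.2.1]heptan-2-ol (silicon shown at C8) | CC(C)(C)[Si](C)(C)OC/C=C(C)/C(=C/[C@]12O[C@H](CC1(C)C)C[C@@]2(C)O)[Si](OCC)(OCC)OCC | intermediate
14 | (1S,2R,4R)-1-[(1E,3E)-5-hydroxy-3-methylpenta-1,3-dien-1-yl]-2,6,6-trimethyl-7-oxabicyclo[2.2.1]heptan-2-ol | OC/C=C(C)/C=C/[C@]12O[C@H](CC1(C)C)C[C@@]2(C)O | intermediate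
15 | (2E,4E)-5-[(1S,2R,4R)-2-hydroxy-2,6,6-trimethyl-7-oxabicyclo[2.2.1]heptan-1-yl]-3-methylpenta-2,4-dienal | O=C/C=C(C)/C=C/[C@]12O[C@H](CC1(C)C)C[C@@]2(C)O | intermediate
16 | prop-2-yn-1-ol | C#CCO | starting material
17 | {[(2E)-3-(dimethylalumanyl)-2-methylprop-2-en-1-yl]oxy}(dimethyl)alumane (alkenylalane) | C[Al](C)/C=C(C)/CO[Al](C)C | intermediate
18 | (2E)-3-iodo-2-methylprop-2-en-1-ol | OC/C(C)=C/I | intermediate
19 | (1E)-3-bromo-1-iodo-2-methylprop-1-ene | BrC/C(C)=C/I | intermediate
20 | diethyl [(2E)-3-iodo-2-methylprop-2-en-1-yl]phosphonate | CCOP(=O)(OCC)C/C(C)=C/I | intermediate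
21 | lithium salt of phosphonate 20 (carbanion at the carbon next to phosphorus) | [Li+].CCOP(=O)(OCC)[CH-]/C(C)=C/I | intermediate
22 | (1S,2R,4R)-1-[(1E,3E,5E,7E)-8-iodo-3,7-dimethylocta-1,3,5,7-tetraen-1-yl]-2,6,6-trimethyl-7-oxabicyclo[2.2.1]heptan-2-ol (left half) | I/C=C(C)/C=C/C=C(C)/C=C/[C@]12O[C@H](CC1(C)C)C[C@@]2(C)O | intermediate
23 | (1S,2S,5R,6S)-5-[(3E)-5-{[tert-butyl(dimethyl)silyl]oxy}-3-methylpent-3-en-1-yn-1-yl]-4,4,6-trimethyl-7-oxabicyclo[4.1.0]heptane-2,5-diol | CC(C)(C)[Si](C)(C)OC/C=C(C)/C#C[C@]1(O)C(C)(C)C[C@H](O)[C@@H]2O[C@]12C | intermediate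
24 | (1S,2R,5R,6S)-5-[(3E)-5-{[tert-butyl(dimethyl)silyl]oxy}-3-methylpent-3-en-1-yn-1-yl]-5-hydroxy-4,4,6-trimethyl-7-oxabicyclo[4.1.0]heptan-2-yl benzoate | CC(C)(C)[Si](C)(C)OC/C=C(C)/C#C[C@]1(O)C(C)(C)C[C@@H](OC(=O)c3ccccc3)[C@@H]2O[C@]12C | intermediate
25 | (1S,2S,4R)-1-[(1E,3E)-5-{[tert-butyl(dimethyl)silyl]oxy}-3-methylpenta-1,3-dien-1-yl]-2,6,6-trimethylcyclohexane-1,2,4-triol | CC(C)(C)[Si](C)(C)OC/C=C(C)/C=C/[C@]1(O)C(C)(C)C[C@@H](O)C[C@]1(C)O | intermediate
26 | (1S,2S,4R)-1-[(1E,3E)-5-hydroxy-3-methylpenta-1,3-dien-1-yl]-2,6,6-trimethylcyclohexane-1,2,4-triol | OC/C=C(C)/C=C/[C@]1(O)C(C)(C)C[C@@H](O)C[C@]1(C)O | intermediate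
27 | (2E,4E)-3-methyl-5-[(1S,2S,4R)-1,2,4-trihydroxy-2,6,6-trimethylcyclohexyl]penta-2,4-dienal | O=C/C=C(C)/C=C/[C@]1(O)C(C)(C)C[C@@H](O)C[C@]1(C)O | intermediate
28 | sodium salt of phosphonate 20 (carbanion at the carbon next to phosphorus) | [Na+].CCOP(=O)(OCC)[CH-]/C(C)=C/I | intermediate
29 | (1S,2S,4R)-1-[(1E,3E,5E,7E)-8-iodo-3,7-dimethylocta-1,3,5,7-tetraen-1-yl]-2,6,6-trimethylcyclohexane-1,2,4-triol | I/C=C(C)/C=C/C=C(C)/C=C/[C@]1(O)C(C)(C)C[C@@H](O)C[C@]1(C)O | intermediate
30 | (E)-1,2-bis(tributylstannyl)ethene | CCCC[Sn](CCCC)(CCCC)/C=C/[Sn](CCCC)(CCCC)CCCC | starting material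
31 | (1S,2S,4R)-1-[(1E,3E,5E,7E,9E)-3,7-dimethyl-10-(tributylstannyl)deca-1,3,5,7,9-pentaen-1-yl]-2,6,6-trimethylcyclohexane-1,2,4-triol (right half) | CCCC[Sn](CCCC)(CCCC)/C=C/C=C(C)/C=C/C=C(C)/C=C/[C@]1(O)C(C)(C)C[C@@H](O)C[C@]1(C)O | intermediate
32 | (all-E)-(3R,5R,6S,3'R,5'S,6'S)-3,6-epoxy-5,6,5',6'-tetrahydro-β,β-carotene-5,3',5',6'-tetrol | CC(/C=C/C=C(C)/C=C/[C@]12O[C@H](CC1(C)C)C[C@@]2(C)O)=C\C=C\C=C(C)\C=C\C=C(C)\C=C\[C@]1(O)C(C)(C)C[C@@H](O)C[C@]1(C)O | target

**Step count and risks**
Total steps: 22. Longest linear sequence: 11 steps (steps 1, 3, 4, 5, 6, 7, 8, 9, 10, 14, 22; the right-half line has 10).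

The three steps most likely to fail, riskiest first:

Step 7. What may go wrong: the alkoxide may eliminate the mesylate, or the displacement at C3 (a carbon flanked by the oxirane) may stall, so that the oxygen bridge does not close; the hindered endo hydride attack of step 8 adds to this risk. Fallback (sets out from 9, comes back at 12): the order of events would be reversed and the ring closed without sulfonate or base. LiEt3BH would open the oxirane of 9 at C4 (trans to the oxirane oxygen, the alkyne staying intact) to give the alkynyl triol F1. A Mitsunobu cyclodehydration (PPh3, DIAD, THF) would then activate only the secondary C3 hydroxyl, which the C6 hydroxyl displaces with inversion under neutral conditions, where no alkoxide is present to trigger a 1,3-fragmentation. This gives 12 directly and bypasses step 8.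

Step 15. What may go wrong: oxygen delivery may be directed by the tertiary C6 hydroxyl instead of the C3 hydroxyl, so that facial control of the epoxidation is lost. Fallback (sets out from 7, comes back at 23): the competing director would be removed by protection. The tertiary hydroxyl of 7 would be silylated (TMSOTf, 2,6-lutidine) to give the silyl ether acetate F2. The acetate would be cleaved with DIBAL-H at −78 °C to give the mono-alcohol F3, in which C3–OH is the only free hydroxyl. VO(acac)2/t-BuOOH epoxidation would then give the epoxy alcohol F4, and mild methanolysis (K2CO3, MeOH) of the trimethylsilyl ether would give 23.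

Step 9. What may go wrong: hydrosilylation of the hindered conjugated enyne next to the quaternary bridgehead may be incomplete, or alkene geometry may erode during protodesilylation. Fallback (sets out from 12, comes back at 14): cis-reduction followed by isomerisation would replace the trans-hydrosilylation. Semi-hydrogenation over lead-poisoned Pd/CaCO3 (Lindlar catalyst, quinoline, H2) would give the (7Z)-diene silyl ether F5. The sterically compressed Z alkene next to the bridgehead would be isomerised with a trace of I2 in daylight to the (7E)-diene silyl ether F6, and TBAF would remove the silyl group to give 14.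

**Further compounds**
F1 | step 7 | (1R,2R,4S)-1-[(3E)-5-{[tert-butyl(dimethyl)silyl]oxy}-3-methylpent-3-en-1-yn-1-yl]-2,6,6-trimethylcyclohexane-1,2,4-triol | CC(C)(C)[Si](C)(C)OC/C=C(C)/C#C[C@]1(O)C(C)(C)C[C@H](O)C[C@@]1(C)O
F2 | step 15 | (1S,4S)-4-[(3E)-5-{[tert-butyl(dimethyl)silyl]oxy}-3-methylpent-3-en-1-yn-1-yl]-3,5,5-trimethyl-4-[(trimethylsilyl)oxy]cyclohex-2-en-1-yl acetate | CC(C)(C)[Si](C)(C)OC/C=C(C)/C#C[C@]1(O[Si](C)(C)C)C(C)(C)C[C@H](OC(C)=O)C=C1C
F3 | step 15 | (1S,4S)-4-[(3E)-5-{[tert-butyl(dimethyl)silyl]oxy}-3-methylpent-3-en-1-yn-1-yl]-3,5,5-trimethyl-4-[(trimethylsilyl)oxy]cyclohex-2-en-1-ol | CC(C)(C)[Si](C)(C)OC/C=C(C)/C#C[C@]1(O[Si](C)(C)C)C(C)(C)C[C@H](O)C=C1C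
F4 | step 15 | (1S,2S,5R,6S)-5-[(3E)-5-{[tert-butyl(dimethyl)silyl]oxy}-3-methylpent-3-en-1-yn-1-yl]-4,4,6-trimethyl-5-[(trimethylsilyl)oxy]-7-oxabicyclo[4.1.0]heptan-2-ol | CC(C)(C)[Si](C)(C)OC/C=C(C)/C#C[C@]1(O[Si](C)(C)C)C(C)(C)C[C@H](O)[C@@H]2O[C@]12C
F5 | step 9 | (1S,2R,4R)-1-[(1Z,3E)-5-{[tert-butyl(dimethyl)silyl]oxy}-3-methylpenta-1,3-dien-1-yl]-2,6,6-trimethyl-7-oxabicyclo[2.2.1]heptan-2-ol | CC(C)(C)[Si](C)(C)OC/C=C(C)/C=C\[C@]12O[C@H](CC1(C)C)C[C@@]2(C)O
F6 | step 9 | (1S,2R,4R)-1-[(1E,3E)-5-{[tert-butyl(dimethyl)silyl]oxy}-3-methylpenta-1,3-dien-1-yl]-2,6,6-trimethyl-7-oxabicyclo[2.2.1]heptan-2-ol | CC(C)(C)[Si](C)(C)OC/C=C(C)/C=C/[C@]12O[C@H](CC1(C)C)C[C@@]2(C)O
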